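**Plan**
- Retrosynthesis: the three MOM ethers and the C3 hydroxyl are removed, ring C is opened at O1–C2, and the C4a–C4 and C4–C3 bonds are then cut in one operation.
- That cut is possible because C4 is a single carbonyl carbon standing between C4a of ring A and the C3–C2 unit that carries ring B. Carbon monoxide can therefore serve as C4, an aryl iodide (iodine on C4a) as ring A, and a terminal arylacetylene as C3–C2–ring B.
- Ring A iodide 8 comes from phloroglucinol: the C8 1,1-dimethylallyl group by aryl prenyl ether Claisen shift, an acetate on the C8a oxygen, and iodine last.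
- Ring B alkyne 23 comes from 6-bromopiperonal: the dimethylpyran by a propargyl ether Claisen cascade, the prenyl group built on the formyl carbon, and the ethynyl group from the bromide.
- Forward order of rings: the pyran on ring B (step 9), the fifteen-carbon ynone chain (step 15), ring C by 6-endo closure (step 16), then the C3 hydroxyl and deprotection.
- Stereochemistry: the target has no stereocentre and no stereogenic double bond, so nothing has to be controlled.

Key step: step 15

Positions are given in flavone numbering (O1, C2, C3, C4, C4a, C5–C8, C8a; ring B primed), also for the fragment atoms that end up there.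

**Route**

Step 1
Reactants: 1 phloroglucinol
Product: 2 3,5-bis(methoxymethoxy)phenol
Conditions: MOMCl (2.0 equiv), i-Pr2NEt (2.5 equiv), THF, 0 °C → rt; chromatography
Reagents that add atoms: chloromethyl methyl ether, COCCl
Why: Williamson-type O-alkylation of phenoxide by an α-chloro ether; the three hydroxyls are equivalent, so two equivalents of the chloride should make the bis-ether the main component of a mixture from which the mono- and tris-ethers are removed by chromatography.

Step 2
Reactants: 2 3,5-bis(methoxymethoxy)phenol; 3 prenyl bromide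
Product: 4 1,3-bis(methoxymethoxy)-5-[(3-methylbut-2-en-1-yl)oxy]benzene
Conditions: K2CO3, acetone, reflux
Reagents that add atoms: none
Why: Williamson ether synthesis: the single free phenoxide should displace the primary allylic bromide by SN2 at oxygen under carbonate conditions that leave the MOM acetals untouched.

Step 3
Reactants: 4 aryl prenyl ether
Product: 6 3,5-bis(methoxymethoxy)-2-(2-methylbut-3-en-2-yl)phenol, via ortho-dienone 5 (not isolated)
Conditions: PhNEt2, 185 °C, argon
Reagents that add atoms: none
Why: Aromatic Claisen rearrangement: the [3,3]-sigmatropic shift should carry the tertiary terminus of the prenyl unit to one of the two equivalent ortho carbons to give dienone 5, whose enolisation restores the arene and places the 1,1-dimethylallyl group (future C8) next to the free hydroxyl (future C8a oxygen); the sp3 centre of 5 is lost on enolisation.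

Step 4
Reactants: 6 reverse-prenylated phenol
Product: 7 3,5-bis(methoxymethoxy)-2-(2-methylbut-3-en-2-yl)phenyl acetate
Conditions: Ac2O, pyridine, DMAP (cat.), CH2Cl2, rt
Reagents that add atoms: acetic anhydride, CC(=O)OC(C)=O
Why: DMAP-catalysed O-acylation of a hindered phenol masks the future O1 as an ester that is inert to tertiary amines, and it removes the hydroxyl that could otherwise capture an iodonium ion formed at the neighbouring vinyl group in the next step.

Step 5
Reactants: 7 aryl acetate
Product: 8 2-iodo-3,5-bis(methoxymethoxy)-6-(2-methylbut-3-en-2-yl)phenyl acetate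
Conditions: NIS (1.05 equiv), CF3CO2H (10 mol %), MeCN, 0 °C, dark
Reagents that add atoms: N-iodosuccinimide, O=C1CCC(=O)N1I
Why: Electrophilic aromatic iodination: the carbon between the acetoxy and a MOM-oxy group is ortho to one ether oxygen and para to the other (the orientation preferred in resorcinol diethers), whereas the other free carbon is wedged between both MOM ethers and is para only to the weakly donating acetate, so substitution should occur at the future C4a, and the electron-rich arene should react much faster than the unactivated monosubstituted alkene.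

Step 6
Reactants: 9 6-bromopiperonal
Product: 10 2-bromo-4,5-dihydroxybenzaldehyde
Conditions: BBr3, CH2Cl2, −78 °C → rt; then H2O
Reagents that add atoms: none
Why: Lewis acid cleavage of the methylenedioxy acetal by BBr3, a standard unmasking of catechols that tolerates aryl aldehydes and aryl bromides, should give the catechol after aqueous work-up.

Step 7
Reactants: 10 bromocatechol aldehyde
Product: 11 2-bromo-5-hydroxy-4-(methoxymethoxy)benzaldehyde
Conditions: MOMCl (1.05 equiv), K2CO3 (1.1 equiv), acetone, 0 °C → rt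
Reagents that add atoms: chloromethyl methyl ether, COCCl
Why: Regioselective Williamson-type alkylation: the hydroxyl para to the formyl group is the more acidic, so one equivalent of carbonate should generate and alkylate that phenoxide, as is routine for 3,4-dihydroxybenzaldehydes.

Step 8
Reactants: 11 mono-MOM phenol; 12 3-chloro-3-methylbut-1-yne
Product: 13 2-bromo-4-(methoxymethoxy)-5-[(2-methylbut-3-yn-2-yl)oxy]benzaldehyde
Conditions: DBU, CuCl2·2H2O (1 mol %), MeCN, 0 °C → rt
Reagents that add atoms: none
Why: Copper-catalysed O-propargylation of a phenol with a tertiary propargylic chloride, the usual entry to aryl 1,1-dimethylpropargyl ethers, should take place at the one remaining hydroxyl.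

Step 9
Reactants: 13 aryl propargyl ether
Product: 16 6-bromo-8-(methoxymethoxy)-2,2-dimethyl-2H-chromene-5-carbaldehyde, via allenylphenol 14 (not isolated), via ortho-quinone methide 15 (not isolated)
Conditions: PhNEt2, 180 °C, argon
Reagents that add atoms: none
Why: Propargyl aryl ether Claisen cascade: [3,3]-shift and enolisation give allenylphenol 14, a 1,5-hydrogen shift gives ortho-quinone methide 15, and oxa-6π-electrocyclisation closes the 2,2-dimethyl-2H-pyran; the only free ortho carbon lies between the ether oxygen and the formyl-bearing carbon, so a single chromene regioisomer is possible.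

Step 10
Reactants: 16 bromochromene aldehyde; 17 trimethylsilylacetylene
Product: 18 8-(methoxymethoxy)-2,2-dimethyl-6-[(trimethylsilyl)ethynyl]-2H-chromene-5-carbaldehyde
Conditions: PdCl2(PPh3)2 (3 mol %), CuI (5 mol %), Et3N, THF, 60 °C, sealed tube
Reagents that add atoms: none
Why: Sonogashira coupling: the formyl group ortho to bromine activates the C–Br bond towards oxidative addition, so the standard palladium/copper system should install the silyl-protected ethynyl group that becomes C3–C2.

Step 11
Reactants: 18 silylethynyl aldehyde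
Product: 19 {8-(methoxymethoxy)-2,2-dimethyl-6-[(trimethylsilyl)ethynyl]-2H-chromen-5-yl}methanol
Conditions: NaBH4, THF/EtOH, 0 °C
Reagents that add atoms: none
Why: Borohydride reduction of an aryl aldehyde to the benzylic alcohol is chemoselective in the presence of the silylalkyne, the chromene double bond and the MOM acetal.

Step 12
Reactants: 19 benzylic alcohol
Product: 20 5-(bromomethyl)-8-(methoxymethoxy)-2,2-dimethyl-6-[(trimethylsilyl)ethynyl]-2H-chromene
Conditions: CBr4, PPh3, CH2Cl2, 0 °C; used without storage
Reagents that add atoms: carbon tetrabromide, BrC(Br)(Br)Br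
Why: Appel reaction: the alkoxyphosphonium ion is displaced by bromide under neutral conditions that spare the MOM acetal, and the electron-rich benzylic bromide is carried on at once.

Step 13
Reactants: 20 benzylic bromide; 21 2-methylprop-1-enylmagnesium bromide
Product: 22 8-(methoxymethoxy)-2,2-dimethyl-5-(3-methylbut-2-en-1-yl)-6-[(trimethylsilyl)ethynyl]-2H-chromene
Conditions: CuI (10 mol %), THF, −30 → 0 °C
Reagents that add atoms: none
Why: Copper-catalysed cross-coupling of a benzylic bromide with an alkenyl Grignard reagent (substitution by an alkenylcuprate) forms the ArCH2–CH= bond, and because the double bond arrives with the nucleophile the prenyl group cannot appear in transposed form.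

Step 14
Reactants: 22 silylalkyne
Product: 23 6-ethynyl-8-(methoxymethoxy)-2,2-dimethyl-5-(3-methylbut-2-en-1-yl)-2H-chromene
Conditions: K2CO3 (cat.), MeOH/THF, rt
Reagents that add atoms: none
Why: Methoxide-mediated protodesilylation of a trimethylsilylalkyne frees the terminal alkyne without touching the MOM ether, the prenyl group or the chromene.

Step 15
Reactants: 8 ring A aryl iodide; 24 carbon monoxide; 23 ring B ethynylarene
Product: 25 2-{3-[8-(methoxymethoxy)-2,2-dimethyl-5-(3-methylbut-2-en-1-yl)-2H-chromen-6-yl]prop-2-ynoyl}-3,5-bis(methoxymethoxy)-6-(2-methylbut-3-en-2-yl)phenyl acetate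
Conditions: PdCl2(PPh3)2 (5 mol %), Et3N (3 equiv), CO (5 bar), THF, 50 °C, no copper salt
Reagents that add atoms: none
Why: Zerovalent palladium, formed from PdCl2(PPh3)2 under CO and amine, should insert into the C4a–I bond of 8; migratory insertion of CO gives an aroylpalladium iodide, alkyne 23 is palladated with Et3N as base, and reductive elimination forms the C4a–C4 and C4–C3 bonds of ynone 25. The closest known reaction type is the copper-free carbonylative Sonogashira coupling of ortho-acyloxy aryl iodides with arylacetylenes used for flavone synthesis. No ring closes and no stereocentre is created in this step. The selectivity needed is acyl transfer over direct alkynylation: the two oxygen substituents flanking the C–Pd bond should slow alkynyl transfer to the crowded arylpalladium more than insertion of the small CO ligand, and CO pressure in the absence of a copper acetylide reinforces this. Premature cyclisation is excluded because the C8a oxygen is acetylated and Et3N, a tertiary amine, neither cleaves the acetate nor adds to the ynone.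

Step 16
Reactants: 25 ynone acetate
Product: 28 5,7-bis(methoxymethoxy)-2-[8-(methoxymethoxy)-2,2-dimethyl-5-(3-methylbut-2-en-1-yl)-2H-chromen-6-yl]-8-(2-methylbut-3-en-2-yl)-4H-chromen-4-one, via enaminone acetate 26 (not isolated), via enaminone phenol 27 (not isolated)
Conditions: Et2NH (10 equiv), DBU (1 equiv), DMF, rt → 40 °C
Reagents that add atoms: none
Why: Aza-Michael addition of Et2NH to the ynone gives enaminone 26, aminolysis of the aryl acetate frees phenol 27, and 6-endo-trig addition–elimination at C2 with loss of Et2NH closes ring C; the prior amine addition removes the alkyne that a phenoxide could attack in 5-exo mode, and because the C8a oxygen stands next to the 1,1-dimethylallyl group only the 8-substituted flavone can form.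

Step 17
Reactants: 28 tris-MOM flavone
Product: 31 3-hydroxy-5,7-bis(methoxymethoxy)-2-[8-(methoxymethoxy)-2,2-dimethyl-5-(3-methylbut-2-en-1-yl)-2H-chromen-6-yl]-8-(2-methylbut-3-en-2-yl)-4H-chromen-4-one, via 3-lithioflavone 29 (not isolated), via flavone-3-boronate 30 (not isolated)
Conditions: LiN(i-Pr)2 (1.3 equiv), THF, −78 °C; B(OMe)3 (2 equiv), −78 → 0 °C; AcOH, 30% aq. H2O2, 0 °C → rt
Reagents that add atoms: hydrogen peroxide, OO
Why: Carbonyl-directed lithiation–borylation–oxidation of a flavone: the amide base should remove the C3 vinylic proton next to the coordinating C4 carbonyl to give 29, trimethyl borate converts it to boronate 30, and peroxide oxidation with 1,2-migration from boron to oxygen gives the C3 hydroxyl, an established conversion of alkoxyflavones into flavonols.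

Step 18
Reactants: 31 tris-MOM flavonol
Product: 32 Broussoflavonol D
Conditions: 3 M aq. HCl/MeOH (1:10), 40 °C
Reagents that add atoms: none
Why: Acid-catalysed methanolysis of the three MOM acetals, the usual last step for prenylated flavonoids, should free the C5, C7 and C5′ hydroxyls under conditions too mild to protonate the vinyl, prenyl or chromene double bonds.

**Compound list**
1 | phloroglucinol | Oc1cc(O)cc(O)c1 | starting material
2 | 3,5-bis(methoxymethoxy)phenol | Oc1cc(OCOC)cc(OCOC)c1 | intermediate
3 | prenyl bromide (1-bromo-3-methylbut-2-ene) | CC(C)=CCBr | starting material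
4 | 1,3-bis(methoxymethoxy)-5-[(3-methylbut-2-en-1-yl)oxy]benzene | CC(C)=CCOc1cc(OCOC)cc(OCOC)c1 | intermediate
5 | 3,5-bis(methoxymethoxy)-6-(2-methylbut-3-en-2-yl)cyclohexa-2,4-dien-1-one (ortho-dienone, racemic, not isolated) | C=CC(C)(C)C1C(=O)C=C(OCOC)C=C1OCOC | intermediate
6 | 3,5-bis(methoxymethoxy)-2-(2-methylbut-3-en-2-yl)phenol | C=CC(C)(C)c1c(O)cc(OCOC)cc1OCOC | intermediate
7 | 3,5-bis(methoxymethoxy)-2-(2-methylbut-3-en-2-yl)phenyl acetate | C=CC(C)(C)c1c(OC(C)=O)cc(OCOC)cc1OCOC | intermediate
8 | 2-iodo-3,5-bis(methoxymethoxy)-6-(2-methylbut-3-en-2-yl)phenyl acetate | C=CC(C)(C)c1c(OC(C)=O)c(I)c(OCOC)cc1OCOC | intermediate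
9 | 6-bromopiperonal | O=Cc1cc2OCOc2cc1Br | starting material
10 | 2-bromo-4,5-dihydroxybenzaldehyde | O=Cc1cc(O)c(O)cc1Br | intermediate
11 | 2-bromo-5-hydroxy-4-(methoxymethoxy)benzaldehyde | O=Cc1cc(O)c(OCOC)cc1Br | intermediate
12 | 3-chloro-3-methylbut-1-yne | C#CC(C)(C)Cl | starting material
13 | 2-bromo-4-(methoxymethoxy)-5-[(2-methylbut-3-yn-2-yl)oxy]benzaldehyde | O=Cc1cc(OC(C)(C)C#C)c(OCOC)cc1Br | intermediate
14 | 2-bromo-5-hydroxy-4-(methoxymethoxy)-6-(3-methylbuta-1,2-dien-1-yl)benzaldehyde (allenylphenol, not isolated) | O=Cc1c(C=C=C(C)C)c(O)c(OCOC)cc1Br | intermediate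
15 | 2-bromo-4-(methoxymethoxy)-6-(3-methylbut-2-en-1-ylidene)-5-oxocyclohexa-1,3-diene-1-carbaldehyde (ortho-quinone methide, not isolated) | O=CC1=C(Br)C=C(OCOC)C(=O)C1=CC=C(C)C | intermediate
16 | 6-bromo-8-(methoxymethoxy)-2,2-dimethyl-2H-chromene-5-carbaldehyde | O=Cc1c(Br)cc(OCOC)c2OC(C)(C)C=Cc12 | intermediate
17 | trimethylsilylacetylene | C#C[Si](C)(C)C | starting material
18 | 8-(methoxymethoxy)-2,2-dimethyl-6-[(trimethylsilyl)ethynyl]-2H-chromene-5-carbaldehyde | O=Cc1c(C#C[Si](C)(C)C)cc(OCOC)c2OC(C)(C)C=Cc12 | intermediate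
19 | {8-(methoxymethoxy)-2,2-dimethyl-6-[(trimethylsilyl)ethynyl]-2H-chromen-5-yl}methanol | OCc1c(C#C[Si](C)(C)C)cc(OCOC)c2OC(C)(C)C=Cc12 | intermediate
20 | 5-(bromomethyl)-8-(methoxymethoxy)-2,2-dimethyl-6-[(trimethylsilyl)ethynyl]-2H-chromene | BrCc1c(C#C[Si](C)(C)C)cc(OCOC)c2OC(C)(C)C=Cc12 | intermediate
21 | 2-methylprop-1-enylmagnesium bromide (THF solution) | CC(C)=C[Mg]Br | starting material
22 | 8-(methoxymethoxy)-2,2-dimethyl-5-(3-methylbut-2-en-1-yl)-6-[(trimethylsilyl)ethynyl]-2H-chromene | CC(C)=CCc1c(C#C[Si](C)(C)C)cc(OCOC)c2OC(C)(C)C=Cc12 | intermediate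
23 | 6-ethynyl-8-(methoxymethoxy)-2,2-dimethyl-5-(3-methylbut-2-en-1-yl)-2H-chromene | C#Cc1cc(OCOC)c2OC(C)(C)C=Cc2c1CC=C(C)C | intermediate
24 | carbon monoxide | [C-]#[O+] | starting material
25 | 2-{3-[8-(methoxymethoxy)-2,2-dimethyl-5-(3-methylbut-2-en-1-yl)-2H-chromen-6-yl]prop-2-ynoyl}-3,5-bis(methoxymethoxy)-6-(2-methylbut-3-en-2-yl)phenyl acetate | C=CC(C)(C)c1c(OC(C)=O)c(C(=O)C#Cc2cc(OCOC)c3OC(C)(C)C=Cc3c2CC=C(C)C)c(OCOC)cc1OCOC | intermediate
26 | 2-{3-(diethylamino)-3-[8-(methoxymethoxy)-2,2-dimethyl-5-(3-methylbut-2-en-1-yl)-2H-chromen-6-yl]prop-2-enoyl}-3,5-bis(methoxymethoxy)-6-(2-methylbut-3-en-2-yl)phenyl acetate (enaminone acetate, geometry not defined, not isolated) | C=CC(C)(C)c1c(OC(C)=O)c(C(=O)C=C(N(CC)CC)c2cc(OCOC)c3OC(C)(C)C=Cc3c2CC=C(C)C)c(OCOC)cc1OCOC | intermediate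
27 | 3-(diethylamino)-1-[2-hydroxy-4,6-bis(methoxymethoxy)-3-(2-methylbut-3-en-2-yl)phenyl]-3-[8-(methoxymethoxy)-2,2-dimethyl-5-(3-methylbut-2-en-1-yl)-2H-chromen-6-yl]prop-2-en-1-one (enaminone phenol, geometry not defined, not isolated) | C=CC(C)(C)c1c(O)c(C(=O)C=C(N(CC)CC)c2cc(OCOC)c3OC(C)(C)C=Cc3c2CC=C(C)C)c(OCOC)cc1OCOC | intermediate
28 | 5,7-bis(methoxymethoxy)-2-[8-(methoxymethoxy)-2,2-dimethyl-5-(3-methylbut-2-en-1-yl)-2H-chromen-6-yl]-8-(2-methylbut-3-en-2-yl)-4H-chromen-4-one | C=CC(C)(C)c1c(OCOC)cc(OCOC)c2c(=O)cc(-c3cc(OCOC)c4OC(C)(C)C=Cc4c3CC=C(C)C)oc12 | intermediate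
29 | 3-lithio derivative of flavone 28 (not isolated) | C=CC(C)(C)c1c(OCOC)cc(OCOC)c2c(=O)c([Li])c(-c3cc(OCOC)c4OC(C)(C)C=Cc4c3CC=C(C)C)oc12 | intermediate
30 | dimethyl boronate at C3 of flavone 28 (not isolated) | C=CC(C)(C)c1c(OCOC)cc(OCOC)c2c(=O)c(B(OC)OC)c(-c3cc(OCOC)c4OC(C)(C)C=Cc4c3CC=C(C)C)oc12 | intermediate
31 | 3-hydroxy-5,7-bis(methoxymethoxy)-2-[8-(methoxymethoxy)-2,2-dimethyl-5-(3-methylbut-2-en-1-yl)-2H-chromen-6-yl]-8-(2-methylbut-3-en-2-yl)-4H-chromen-4-one | C=CC(C)(C)c1c(OCOC)cc(OCOC)c2c(=O)c(O)c(-c3cc(OCOC)c4OC(C)(C)C=Cc4c3CC=C(C)C)oc12 | intermediate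
32 | Broussoflavonol D, 3,5,7-trihydroxy-2-[8-hydroxy-2,2-dimethyl-5-(3-methylbut-2-en-1-yl)-2H-chromen-6-yl]-8-(2-methylbut-3-en-2-yl)-4H-chromen-4-one (achiral) | C=CC(C)(C)c1c(O)cc(O)c2c(=O)c(O)c(-c3cc(O)c4c(c3CC=C(C)C)C=CC(C)(C)O4)oc12 | target

**Step count**
Total: 18 steps.
Longest linear sequence: 13 steps (steps 6–14 from 6-bromopiperonal, then steps 15–18); the ring A branch (steps 1–5) joins at step 15.

**Steps most likely to fail**

1. Step 15. Oxidative addition at the electron-rich C–I bond flanked by two oxygen substituents may be slow. Alkynylation may also outrun CO uptake, or the acetate may be lost and the freed phenoxide close in 5-exo mode. The fallback forms the same two bonds one after the other without palladium, sets out from phenol 6 (with alkyne 23) and rejoins the route at flavone 28. Magnesium-phenoxide-directed ortho-formylation of 6 (MgCl2, Et3N, paraformaldehyde, MeCN, reflux) should give 2-hydroxy-4,6-bis(methoxymethoxy)-3-(2-methylbut-3-en-2-yl)benzaldehyde F1, the only free ortho carbon being the future C4a. Alkyne 23 is deprotonated with n-BuLi (THF, −78 °C) to the lithium acetylide F2, which is added to the lithium phenoxide of F1 (from LiN(SiMe3)2) to give, after NH4Cl work-up, the racemic propargylic alcohol F3. MnO2 in CH2Cl2 should oxidise this benzylic–propargylic alcohol to the ortho-hydroxyaryl ynone F4. Et2NH in DMF then adds to F4 to give enaminone phenol 27, which closes to flavone 28.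

2. Step 17. The amide base may deprotonate C6–H between the two MOM ethers or the benzylic–allylic CH2 of the 2′-prenyl group in competition with C3–H, and the peroxide may attack the electron-rich double bonds. The fallback creates the C3–metal bond by halogen–metal exchange and not by deprotonation, sets out from ynone 25 and rejoins at 31. Et2NH alone (THF, rt, no DBU) should stop at enaminone acetate 26, which is isolated in this variant. NIS in CH2Cl2 at 0 °C iodinates the nucleophilic α-carbon of the enaminone to give the α-iodoenaminone acetate F5. K2CO3 in MeOH removes the acetate, and the phenoxide closes 6-endo with loss of Et2NH to give the 3-iodoflavone F6. Iodine–magnesium exchange with i-PrMgCl·LiCl (THF, −40 °C) gives the 3-magnesioflavone F7, which is trapped with B(OMe)3 to boronate 30 and oxidised with AcOH/H2O2 as in step 17 to 31.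

3. Step 5. The iodinating agent may attack the vinyl group, with capture of the iodonium ion by a neighbouring oxygen; substitution may occur at the carbon between the two MOM ethers; or the acid co-catalyst may cost a MOM group. The fallback forms the C–I bond before any alkene is present, sets out from phenol 2 and rejoins at iodide 8. Iodination of 2 (I2, NaHCO3, THF/H2O, 0 °C) at one of its two equivalent ortho carbons should give 2-iodo-3,5-bis(methoxymethoxy)phenol F6a, written below as F8. O-Alkylation with prenyl bromide 3 (K2CO3, acetone) gives the iodinated aryl prenyl ether F9. Claisen rearrangement (PhNEt2, 180 °C) into the one ortho carbon that still bears hydrogen gives 2-iodo-3,5-bis(methoxymethoxy)-6-(2-methylbut-3-en-2-yl)phenol F10. Acetylation as in step 4 then gives 8. (The first compound of this fallback is F8; the interim tag F6a is not used elsewhere.)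

**Further compounds**
F1 | step 15 | 2-hydroxy-4,6-bis(methoxymethoxy)-3-(2-methylbut-3-en-2-yl)benzaldehyde | C=CC(C)(C)c1c(O)c(C=O)c(OCOC)cc1OCOC
F2 | step 15 | lithium acetylide of alkyne 23 | [Li]C#Cc1cc(OCOC)c2OC(C)(C)C=Cc2c1CC=C(C)C
F3 | step 15 | 1-[2-hydroxy-4,6-bis(methoxymethoxy)-3-(2-methylbut-3-en-2-yl)phenyl]-3-[8-(methoxymethoxy)-2,2-dimethyl-5-(3-methylbut-2-en-1-yl)-2H-chromen-6-yl]prop-2-yn-1-ol (racemic) | C=CC(C)(C)c1c(O)c(C(O)C#Cc2cc(OCOC)c3OC(C)(C)C=Cc3c2CC=C(C)C)c(OCOC)cc1OCOC
F4 | step 15 | 1-[2-hydroxy-4,6-bis(methoxymethoxy)-3-(2-methylbut-3-en-2-yl)phenyl]-3-[8-(methoxymethoxy)-2,2-dimethyl-5-(3-methylbut-2-en-1-yl)-2H-chromen-6-yl]prop-2-yn-1-one | C=CC(C)(C)c1c(O)c(C(=O)C#Cc2cc(OCOC)c3OC(C)(C)C=Cc3c2CC=C(C)C)c(OCOC)cc1OCOC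
F5 | step 17 | 2-{3-(diethylamino)-2-iodo-3-[8-(methoxymethoxy)-2,2-dimethyl-5-(3-methylbut-2-en-1-yl)-2H-chromen-6-yl]prop-2-enoyl}-3,5-bis(methoxymethoxy)-6-(2-methylbut-3-en-2-yl)phenyl acetate | C=CC(C)(C)c1c(OC(C)=O)c(C(=O)C(I)=C(N(CC)CC)c2cc(OCOC)c3OC(C)(C)C=Cc3c2CC=C(C)C)c(OCOC)cc1OCOC
F6 | step 17 | 3-iodo-5,7-bis(methoxymethoxy)-2-[8-(methoxymethoxy)-2,2-dimethyl-5-(3-methylbut-2-en-1-yl)-2H-chromen-6-yl]-8-(2-methylbut-3-en-2-yl)-4H-chromen-4-one | C=CC(C)(C)c1c(OCOC)cc(OCOC)c2c(=O)c(I)c(-c3cc(OCOC)c4OC(C)(C)C=Cc4c3CC=C(C)C)oc12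
F7 | step 17 | 3-(chloromagnesio) derivative of flavone 28 | C=CC(C)(C)c1c(OCOC)cc(OCOC)c2c(=O)c([Mg]Cl)c(-c3cc(OCOC)c4OC(C)(C)C=Cc4c3CC=C(C)C)oc12
F8 | step 5 | 2-iodo-3,5-bis(methoxymethoxy)phenol | Oc1cc(OCOC)cc(OCOC)c1I
F9 | step 5 | 2-iodo-1,5-bis(methoxymethoxy)-3-[(3-methylbut-2-en-1-yl)oxy]benzene | CC(C)=CCOc1cc(OCOC)cc(OCOC)c1I
F10 | step 5 | 2-iodo-3,5-bis(methoxymethoxy)-6-(2-methylbut-3-en-2-yl)phenol | C=CC(C)(C)c1c(O)c(I)c(OCOC)cc1OCOC
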